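**Retrosynthetic overview**

1. The target is the malonate diester of two identical (5S,9S,10S,13E)-labda-7,13-dien-15-ol units (labdane numbering); it is cut last at both ester C–O bonds (double Steglich esterification of malonic acid).
2. The E-allylic alcohol terminus (C13=C14, C15, C16) is added late to a terminal alkyne by zirconium-catalysed methylalumination and formaldehyde capture; the alkyne hydrocarbon comes from a bicyclic 7-en-6-one by removal of a temporary C6 carbonyl.
3. Enabling feature: in ring B (C5, C6, C7, C8, C9, C10) the C7=C8 double bond lies directly across from the C5–C10 ring-fusion bond, so C5–C6–C7 can be an acetone unit (C6 a temporary ketone) and C8–C9–C10 an α-branched enone unit (C8 the acetyl carbon, C10 the β-carbon), joined through C1–C4 with the gem-dimethyl group on C4.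
4. Key disconnection: C5–C10 and C7=C8 together, back to an acyclic, achiral E-enedione; a chiral-ketimine Michael/aldol double annulation closes ring A first (C5–C10), then ring B (C7=C8), and sets C5, C9 and C10.
5. The enedione is assembled from acetylacetone, a silylated bromobutyne, mesityl oxide and allyltrimethylsilane by alkylation, E-selective enol tosylation and Negishi coupling.

Key step: step 6

Remark: atoms are numbered as in labdane (C17 is the methyl on C8, C20 the methyl on C10); α/β denote the faces of the trans-decalin, β being the face of the C10 methyl.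
Remark: induction by the amine in step 6 is expected to follow the aza-ene model (bond formation on the face anti to phenyl on the enamine); the amine is used as the enantiomer that delivers the drawn configuration.

**Route**

Step 1
Reactants: 1 pentane-2,4-dione; 2 (4-bromobut-1-yn-1-yl)trimethylsilane
Product: 3 3-[4-(trimethylsilyl)but-3-yn-1-yl]pentane-2,4-dione
Conditions: K2CO3, NaI (cat.), acetone, reflux
Reagents that add atoms: none
Why: C-alkylation of the doubly stabilised acetylacetone enolate by a primary bromide (SN2 with Finkelstein assistance) is routine, the mild carbonate should leave the silylalkyne intact, and no stereocentre is formed.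

Step 2
Reactants: 3 3-[4-(trimethylsilyl)but-3-yn-1-yl]pentane-2,4-dione
Product: 4 (E)-4-oxo-3-[4-(trimethylsilyl)but-3-yn-1-yl]pent-2-en-2-yl 4-methylbenzenesulfonate (tosyloxy group trans to the acetyl group)
Conditions: TsCl, N-methylimidazole, Et3N, CH2Cl2, 0 °C
Reagents that add atoms: p-toluenesulfonyl chloride, Cc1ccc(cc1)S(Cl)(=O)=O
Why: O-sulfonylation of a symmetric 1,3-diketone (stereodefined enol tosylate formation) has no regiochemical issue, and under non-chelating amine conditions the enolate should react from its extended form to place the tosyloxy group trans to the remaining acetyl group, the geometry that later puts the acetyl group cis to the C10 methyl.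

Step 3
Reactants: 5 4-methylpent-3-en-2-one (mesityl oxide); 6 allyltrimethylsilane
Product: 7 4,4-dimethylhept-6-en-2-one
Conditions: TiCl4, CH2Cl2, −78 °C; then H2O
Reagents that add atoms: none
Why: Hosomi–Sakurai conjugate allylation of a β,β-disubstituted enone under TiCl4 activation should form the quaternary C4 directly; no stereocentre arises.

Step 4
Reactants: 7 4,4-dimethylhept-6-en-2-one
Product: 8 7-bromo-4,4-dimethylheptan-2-one
Conditions: HBr, (PhCO2)2 (cat.), hexane, 0 °C
Reagents that add atoms: hydrogen bromide, Br
Why: Radical-chain anti-Markovnikov hydrobromination (Kharasch peroxide effect) should place bromine on the terminal carbon and leave the hindered methyl ketone untouched.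

Step 5
Reactants: 8 7-bromo-4,4-dimethylheptan-2-one; 4 (E)-enol tosylate
Product: 10 (E)-4,8,8-trimethyl-3-[4-(trimethylsilyl)but-3-yn-1-yl]undec-3-ene-2,10-dione, via alkylzinc bromide 9 (not isolated)
Conditions: Zn, LiCl, THF, 50 °C; then 4, PdCl2(dppf) (cat.), THF, 50 °C
Reagents that add atoms: none
Why: Zinc insertion into the primary bromide gives a ketone-tolerant alkylzinc reagent, and Negishi coupling with the activated (vinylogous acyl) enol tosylate should proceed with retention of alkene geometry, so that the acetyl group ends up cis to the methyl on the new tetrasubstituted alkene (E).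

Step 6
Reactants: 10 (E)-enedione; 11 1-phenylethylamine (a single enantiomer, chosen to give 15)
Product: 15 14-(trimethylsilyl)-15,16-dinorlabd-7-en-13-yn-6-one (trans-fused; 5α-H, 9α-H, 10β-methyl), via ketimine 12 (not isolated), via monocyclic ketimine 13 (not isolated), via azadiene 14 (not isolated)
Conditions: enantiopure PhCH(Me)NH2, TsOH (cat.), 4 Å MS, PhMe, 60 → 110 °C; then AcOH, 80 °C; then AcOH, H2O, THF, rt
Reagents that add atoms: water, O
Why: Proposed new method: the auxiliary amine should condense only with the unhindered, non-conjugated C6 methyl ketone to give ketimine 12, whose secondary-enamine tautomer (C5=C6, N–H syn to C5) attacks the enone β-carbon C10 through C5 in an aza-ene-type Michael addition, the closest known reaction type being the deracemising Michael addition of chiral 1-phenylethylamine ketimines to electron-poor alkenes, used here intramolecularly on a tetrasubstituted enone so that the quaternary centre is created on the acceptor. Ring A closes in a 6-(enolexo)-exo-trig mode (helped by the gem-dimethyl group at C4) through a chair in which the C5–C6 and C10–C9 bonds are equatorial and the smaller C10 methyl is axial, which gives the trans relationship of H-5 and the C10 methyl, while the phenyl group of the auxiliary blocks one enamine face and so fixes the absolute configuration of C5 and C10 (5S,10S in 13, with the face chosen by the amine enantiomer). The N–H hydrogen is passed to C9 inside the same six-membered array, on the face on which the C5–C10 bond forms, so the E geometry of 10 (acetyl cis to the C10 methyl) is translated into H-9 α and the side chain β. Ketimine 13 then tautomerises to its less substituted enamine (C6=C7), which adds to the C8 ketone in a 6-(enolendo)-exo-trig aldol closure of ring B and loses water to give azadiene 14 (a Stork-type enamine annulation), and mild aqueous acid frees enone 15 and the auxiliary. The step needs chemoselective imine formation (the conjugated, tetrasubstituted C8 ketone is far less reactive), aldol closure from C7 onto C8 and not from the C8 methyl onto C6 (nitrogen sits only on C6), and retention at C9 (no strong base is present, and any re-protonation at C9 through the ring B dienamine should occur axially from the α face, away from the C10 methyl, which leads to the same epimer).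

Step 7
Reactants: 15 bicyclic enone
Product: 16 14-(trimethylsilyl)-15,16-dinorlabd-7-en-13-yn-6β-ol
Conditions: NaBH4, CeCl3·7H2O, MeOH, 0 °C
Reagents that add atoms: none
Why: Luche reduction should give clean 1,2-reduction of the enone, hydride approaching C6 from the α face away from the axial methyl groups on C4 and C10 to give the 6β-alcohol (the C6 configuration is removed in step 9).

Step 8
Reactants: 16 6β-allylic alcohol
Product: 17 14-(trimethylsilyl)-15,16-dinorlabd-7-en-13-yn-6β-yl acetate
Conditions: Ac2O, Et3N, DMAP (cat.), CH2Cl2, 40 °C
Reagents that add atoms: acetic anhydride, CC(=O)OC(C)=O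
Why: DMAP-catalysed acylation should convert the hindered axial allylic alcohol into an ionisable allylic acetate with retention at C6.

Step 9
Reactants: 17 allylic acetate
Product: 19 15,16-dinorlabd-7-en-13-yne (5α-H, 9α-H, 10β-methyl), via silylalkyne 18 (not isolated)
Conditions: Pd(PPh3)4 (cat.), LiBHEt3, THF, 0 °C → rt; then MeOH, K2CO3 (cat.), rt
Reagents that add atoms: none
Why: Palladium-catalysed allylic reduction (Tsuji–Trost ionisation by zerovalent palladium to a π-allyl complex, then hydride transfer from LiBHEt3 to the less substituted terminus C6) should remove the oxygen and keep the trisubstituted C7=C8 alkene, and the methoxide present after the methanol quench cleaves the alkynylsilane; C5, C9 and C10 are not touched.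

Step 10
Reactants: 19 terminal alkyne
Product: 21 (13E)-labda-7,13-dien-15-ol, (5S,9S,10S), via alkenylalane 20 (not isolated)
Conditions: Me3Al, Cp2ZrCl2 (cat.), CH2Cl2, rt; then n-BuLi, THF, −78 °C; then (CH2O)n, rt
Reagents that add atoms: trimethylaluminium, C[Al](C)C; formaldehyde (as paraformaldehyde), C=O
Why: Zirconium-catalysed carboalumination (Negishi carboalumination) adds methyl and aluminium syn across the terminal alkyne with methyl on the internal carbon, and hydroxymethylation of the derived aluminate occurs with retention, which should set the 13E alkene; the trisubstituted ring alkene is inert.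

Step 11
Reactants: 21 (13E)-labda-7,13-dien-15-ol (two equivalents); 22 malonic acid
Product: 23 bis[(13E)-labda-7,13-dien-15-yl] malonate (CNP0113044.1)
Conditions: DCC, DMAP (cat.), CH2Cl2, 0 °C → rt
Reagents that add atoms: none
Why: Steglich esterification acylates the primary allylic alcohol under neutral conditions that do not ionise it, both carboxyl groups of malonic acid reacting in turn; no stereocentre is affected.

**Compound list**

1 | pentane-2,4-dione (acetylacetone) | CC(=O)CC(C)=O | starting material
2 | (4-bromobut-1-yn-1-yl)trimethylsilane | C[Si](C)(C)C#CCCBr | starting material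
3 | 3-[4-(trimethylsilyl)but-3-yn-1-yl]pentane-2,4-dione | CC(=O)C(CCC#C[Si](C)(C)C)C(C)=O | intermediate
4 | (E)-4-oxo-3-[4-(trimethylsilyl)but-3-yn-1-yl]pent-2-en-2-yl 4-methylbenzenesulfonate | C/C(OS(=O)(=O)c1ccc(C)cc1)=C(/CCC#C[Si](C)(C)C)C(C)=O | intermediate
5 | 4-methylpent-3-en-2-one (mesityl oxide) | CC(C)=CC(C)=O | starting material
6 | allyltrimethylsilane | C=CC[Si](C)(C)C | starting material
7 | 4,4-dimethylhept-6-en-2-one | CC(=O)CC(C)(C)CC=C | intermediate
8 | 7-bromo-4,4-dimethylheptan-2-one | CC(=O)CC(C)(C)CCCBr | intermediate
9 | (4,4-dimethyl-6-oxoheptyl)zinc bromide | CC(=O)CC(C)(C)CCC[Zn]Br | intermediate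
10 | (E)-4,8,8-trimethyl-3-[4-(trimethylsilyl)but-3-yn-1-yl]undec-3-ene-2,10-dione | CC(=O)/C(CCC#C[Si](C)(C)C)=C(\C)CCCC(C)(C)CC(C)=O | intermediate
11 | 1-phenylethylamine (one enantiomer; hand of the amine not drawn here or in 12–14) | CC(N)c1ccccc1 | starting material
12 | N-(1-phenylethyl) ketimine of 10 at its saturated methyl ketone (labdane C6), enone E | CC(=NC(C)c1ccccc1)CC(C)(C)CCC/C(C)=C(\CCC#C[Si](C)(C)C)C(C)=O | intermediate
13 | monocyclic ketimine: ring A closed (C5–C10), acetimidoyl on C5 and the 1-acetyl-5-(trimethylsilyl)pent-4-ynyl group on C10 trans, C10 methyl axial, C9 set | CC(=NC(C)c1ccccc1)[C@H]1C(C)(C)CCC[C@]1(C)[C@@H](CCC#C[Si](C)(C)C)C(C)=O | intermediate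
14 | N-(1-phenylethyl) imine of enone 15 (1-azadiene, N on C6) | CC1=CC(=NC(C)c2ccccc2)[C@H]2C(C)(C)CCC[C@]2(C)[C@H]1CCC#C[Si](C)(C)C | intermediate
15 | 14-(trimethylsilyl)-15,16-dinorlabd-7-en-13-yn-6-one (5α-H, 9α-H, 10β-methyl) | CC1=CC(=O)[C@H]2C(C)(C)CCC[C@]2(C)[C@H]1CCC#C[Si](C)(C)C | intermediate
16 | 14-(trimethylsilyl)-15,16-dinorlabd-7-en-13-yn-6β-ol | CC1=C[C@@H](O)[C@H]2C(C)(C)CCC[C@]2(C)[C@H]1CCC#C[Si](C)(C)C | intermediate
17 | 14-(trimethylsilyl)-15,16-dinorlabd-7-en-13-yn-6β-yl acetate | CC1=C[C@@H](OC(C)=O)[C@H]2C(C)(C)CCC[C@]2(C)[C@H]1CCC#C[Si](C)(C)C | intermediate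
18 | 14-(trimethylsilyl)-15,16-dinorlabd-7-en-13-yne | CC1=CC[C@H]2C(C)(C)CCC[C@]2(C)[C@H]1CCC#C[Si](C)(C)C | intermediate
19 | 15,16-dinorlabd-7-en-13-yne | CC1=CC[C@H]2C(C)(C)CCC[C@]2(C)[C@H]1CCC#C | intermediate
20 | dimethyl[(13E)-15-norlabda-7,13-dien-14-yl]alane | CC1=CC[C@H]2C(C)(C)CCC[C@]2(C)[C@H]1CC/C(C)=C/[Al](C)C | intermediate
21 | (13E)-labda-7,13-dien-15-ol, (5S,9S,10S) | CC1=CC[C@H]2C(C)(C)CCC[C@]2(C)[C@H]1CC/C(C)=C/CO | intermediate
22 | malonic acid | OC(=O)CC(O)=O | starting material
23 | bis[(5S,9S,10S,13E)-labda-7,13-dien-15-yl] malonate | CC1=CC[C@H]2C(C)(C)CCC[C@]2(C)[C@H]1CC/C(C)=C/COC(=O)CC(=O)OC/C=C(\C)CC[C@H]1C(C)=CC[C@H]2C(C)(C)CCC[C@]12C | target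

**Step count and risks**

Total steps: 11. Longest linear sequence: 9 steps (1, 2, 5, 6, 7, 8, 9, 10, 11).

Steps most likely to fail:

1. Step 6 (Proposed new method). The aza-ene Michael addition onto the tetrasubstituted enone may be too slow, so that thermal decomposition or enone isomerisation competes. Facial control by the auxiliary may be incomplete. The C9 configuration may erode by re-enolisation before ring B closes, and the aldol closure may take the wrong regiochemical course. Fallback with known chemistry, setting out from 10 and returning at 15: ring A is closed by a classical base-mediated enolate Michael addition (KOtBu cat., tBuOH–THF, rt), which should give the racemic trans-1,5-diketone F1 as the thermodynamic ring A isomer. A separate aldol condensation (KOH, MeOH, reflux) then closes ring B to the racemic enone F2; the C9 epimers are separated by chromatography and the unwanted one is re-equilibrated with NaOMe. Preparative chromatography on a chiral stationary phase supplies 15, where the route is rejoined.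

2. Step 9. Hydride may be delivered to the wrong allyl terminus (C8), β-hydride elimination from the π-allyl complex may give a diene, or ionisation of the hindered axial acetate may be slow. Fallback, setting out from 16 and returning at 18: the alcohol is converted (NaH, CS2; then MeI, THF) into the S-methyl xanthate F3, and Barton–McCombie deoxygenation (Bu3SnH, AIBN, PhMe, 80 °C) proceeds through the allyl radical, which should take hydrogen at the less substituted terminus C6 to give 18. This is desilylated with K2CO3 in MeOH as in the second stage of step 9.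

3. Step 5. Protodemetalation or β-hydride elimination of the alkyl organometallic, or loss of alkene geometry through isomerisation of the vinylpalladium intermediate, may lower the yield or the E purity of the enedione. Fallback, setting out from 7 and returning at 10: the ketone is protected (ethylene glycol, TsOH, PhH, reflux) as the dioxolane F4, and hydroboration with 9-BBN (THF, rt) gives the B-alkyl-9-borabicyclononane F5. Suzuki–Miyaura coupling with 4 (PdCl2(dppf), Cs2CO3, DMF–THF, 50 °C) gives the ketal-protected enedione F6, and mild hydrolysis (PPTS, acetone–H2O, rt) returns 10.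

Further compounds
F1 | step 6 | racemic 3-(trans-2-acetyl-1,3,3-trimethylcyclohexyl)-7-(trimethylsilyl)hept-6-yn-2-one (relative configuration of 13) | CC(=O)[C@H]1C(C)(C)CCC[C@]1(C)[C@@H](CCC#C[Si](C)(C)C)C(C)=O.CC(=O)[C@@H]1C(C)(C)CCC[C@@]1(C)[C@H](CCC#C[Si](C)(C)C)C(C)=O
F2 | step 6 | racemic 14-(trimethylsilyl)-15,16-dinorlabd-7-en-13-yn-6-one (racemate of 15) | CC1=CC(=O)[C@H]2C(C)(C)CCC[C@]2(C)[C@H]1CCC#C[Si](C)(C)C.CC1=CC(=O)[C@@H]2C(C)(C)CCC[C@@]2(C)[C@@H]1CCC#C[Si](C)(C)C
F3 | step 9 | O-[14-(trimethylsilyl)-15,16-dinorlabd-7-en-13-yn-6β-yl] S-methyl carbonodithioate | CC1=C[C@@H](OC(=S)SC)[C@H]2C(C)(C)CCC[C@]2(C)[C@H]1CCC#C[Si](C)(C)C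
F4 | step 5 | 2-(2,2-dimethylpent-4-en-1-yl)-2-methyl-1,3-dioxolane | CC1(CC(C)(C)CC=C)OCCO1
F5 | step 5 | 9-[4,4-dimethyl-5-(2-methyl-1,3-dioxolan-2-yl)pentyl]-9-borabicyclo[3.3.1]nonane | CC1(CC(C)(C)CCCB2C3CCCC2CCC3)OCCO1
F6 | step 5 | (E)-4,8,8-trimethyl-9-(2-methyl-1,3-dioxolan-2-yl)-3-[4-(trimethylsilyl)but-3-yn-1-yl]non-3-en-2-one | CC(=O)/C(CCC#C[Si](C)(C)C)=C(\C)CCCC(C)(C)CC1(C)OCCO1
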